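## Retrosynthetic overview

1. The C5 chlorine (NCS) and the 7-O-acetyl group are installed last on a 7-hydroxy bicyclic azaphilone.
2. The azaphilone comes from a resorcinol keto-aldehyde by oxidative dearomatisation with a flavin-dependent monooxygenase, which sets C7. Ring A (the carbocycle) is present from the start as a benzene ring; ring B (the pyran) closes last, spontaneously, after dearomatisation.
3. The keto-aldehyde comes from an ortho-alkynylbenzaldehyde by gold-catalysed 6-endo cyclisation and hydrolysis; the alkyne comes from Sonogashira coupling of 6-bromo-2,4-dihydroxy-3-methylbenzaldehyde with an (S)-dienyne.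
4. The dienyne comes from (S,E)-2,4-dimethylhex-2-enal, made from (S)-2-methylbutanoic acid, which is obtained from tiglic acid by Ru/H8-BINAP asymmetric hydrogenation (first stereocentre).
5. The bromo-aldehyde comes from 2,6-dimethoxytoluene by iridium C–H borylation, bromodeboronation, Vilsmeier formylation and BBr3 demethylation.

Assumption: the flavin-dependent monooxygenase (an AzaH-type enzyme, R-selective at C7 of the non-chlorinated azaphilone; the keto-aldehyde of step 13 is its native substrate type) and phosphite dehydrogenase are used as recombinant E. coli lysates and count as catalysts. The enantiomer sense of step 1 and the R-selectivity of the enzyme are taken from memory of precedent and should be confirmed by optical rotation and CD.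

## Route

Step 1
Reactants: 1 tiglic acid [(E)-2-methylbut-2-enoic acid]
Product: 2 (S)-2-methylbutanoic acid
Conditions: H2 (1.5 atm), Ru(OAc)2[(S)-H8-BINAP] (0.5 mol %), MeOH, 15–20 °C
Reagents that add atoms: none
Why: Carboxylate-directed asymmetric hydrogenation of the trisubstituted alkene, in which the (S)-ligand complex adds H2 to one enantioface and sets the stereocentre as S (about 97 % ee).

Step 2
Reactants: 2 (S)-2-methylbutanoic acid
Product: 3 (S)-2-methylbutan-1-ol
Conditions: LiAlH4, Et2O, 0 °C → reflux; then H2O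
Reagents that add atoms: none
Why: Hydride reduction of the carboxylic acid proceeds through carboxylate and alkoxide stages that do not enolise, so the stereocentre is untouched.

Step 3
Reactants: 3 (S)-2-methylbutan-1-ol
Product: 5 ethyl (S,E)-2,4-dimethylhex-2-enoate, via (S)-2-methylbutanal 4 (not isolated)
Conditions: TEMPO (10 mol %), PhI(OAc)2, CH2Cl2, rt; then Ph3P=C(CH3)CO2Et, rt → 40 °C
Reagents that add atoms: ethyl 2-(triphenylphosphoranylidene)propanoate, CCOC(=O)C(C)=P(c1ccccc1)(c1ccccc1)c1ccccc1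
Why: Base-free nitroxyl oxidation followed by Wittig olefination in the same flask traps the epimerisable aldehyde at once, and the stabilised ylide gives the E-trisubstituted enoate (E:Z > 95:5).

Step 4
Reactants: 5 ethyl (S,E)-2,4-dimethylhex-2-enoate
Product: 6 (S,E)-2,4-dimethylhex-2-en-1-ol
Conditions: DIBAL-H (2.2 equiv), CH2Cl2, −78 → 0 °C; then H2O
Reagents that add atoms: none
Why: DIBAL-H reduces the enoate 1,2 to the allylic alcohol without touching alkene geometry or the stereocentre.

Step 5
Reactants: 6 (S,E)-2,4-dimethylhex-2-en-1-ol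
Product: 7 (S,E)-2,4-dimethylhex-2-enal
Conditions: MnO2 (15 equiv), CH2Cl2, rt
Reagents that add atoms: none
Why: Neutral, selective allylic oxidation with MnO2 stops at the enal and causes no isomerisation or epimerisation.

Step 6
Reactants: 7 (S,E)-2,4-dimethylhex-2-enal
Product: 8 trimethyl[(3E,5E,7S)-5,7-dimethylnona-3,5-dien-1-yn-1-yl]silane
Conditions: (EtO)2P(O)CH2C≡CSiMe3, LiHMDS, THF, −78 °C → rt
Reagents that add atoms: diethyl [3-(trimethylsilyl)prop-2-yn-1-yl]phosphonate, CCOP(=O)(CC#C[Si](C)(C)C)OCC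
Why: Horner–Wadsworth–Emmons olefination with the silyl-capped propargyl phosphonate builds the new disubstituted alkene E-selectively (minor Z isomer removed by chromatography), and the enal has no α-hydrogen to lose.

Step 7
Reactants: 8 trimethyl[(3E,5E,7S)-5,7-dimethylnona-3,5-dien-1-yn-1-yl]silane
Product: 9 (3E,5E,7S)-5,7-dimethylnona-3,5-dien-1-yne
Conditions: K2CO3 (cat.), MeOH, rt; pentane extraction, used as a concentrated solution (volatile)
Reagents that add atoms: none
Why: Methanolysis of the alkynyl–silicon bond frees the terminal alkyne under conditions too mild to affect the diene or the stereocentre.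

Step 8
Reactants: 10 2,6-dimethoxytoluene
Product: 11 2-(3,5-dimethoxy-4-methylphenyl)-4,4,5,5-tetramethyl-1,3,2-dioxaborolane
Conditions: B2pin2 (0.55 equiv), [Ir(OMe)(cod)]2 (1 mol %), 4,4'-di-tert-butyl-2,2'-bipyridine (2 mol %), THF, 80 °C
Reagents that add atoms: bis(pinacolato)diboron, CC1(C)OB(OC1(C)C)B1OC(C)(C)C(C)(C)O1
Why: Iridium-catalysed C–H borylation is sterically controlled and goes to the only C–H flanked by two hydrogens, para to the methyl group.

Step 9
Reactants: 11 2-(3,5-dimethoxy-4-methylphenyl)-4,4,5,5-tetramethyl-1,3,2-dioxaborolane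
Product: 12 5-bromo-1,3-dimethoxy-2-methylbenzene
Conditions: CuBr2 (3 equiv), MeOH/H2O 1:1, 80 °C
Reagents that add atoms: copper dibromide, [Cu+2].[Br-].[Br-]
Why: Copper-mediated bromodeboronation replaces boron by bromine at the same carbon, giving a substitution pattern that electrophilic bromination cannot reach.

Step 10
Reactants: 12 5-bromo-1,3-dimethoxy-2-methylbenzene
Product: 13 6-bromo-2,4-dimethoxy-3-methylbenzaldehyde
Conditions: POCl3, DMF, 0 → 90 °C; then ice-water
Reagents that add atoms: N,N-dimethylformamide, CN(C)C=O; water, O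
Why: Vilsmeier–Haack formylation can only attack the two equivalent free positions (ortho and para to the methoxy groups), so a single regioisomer forms.

Step 11
Reactants: 13 6-bromo-2,4-dimethoxy-3-methylbenzaldehyde
Product: 14 6-bromo-2,4-dihydroxy-3-methylbenzaldehyde
Conditions: BBr3 (4 equiv), CH2Cl2, −78 °C → rt; then H2O
Reagents that add atoms: none
Why: Lewis-acid cleavage of both aryl methyl ethers is done here, on a robust small molecule, so that no harsh deprotection is needed once the polyene is present.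

Step 12
Reactants: 14 6-bromo-2,4-dihydroxy-3-methylbenzaldehyde; 9 (3E,5E,7S)-5,7-dimethylnona-3,5-dien-1-yne
Product: 15 2,4-dihydroxy-3-methyl-6-[(3E,5E,7S)-5,7-dimethylnona-3,5-dien-1-yn-1-yl]benzaldehyde
Conditions: PdCl2(PPh3)2 (5 mol %), CuI (10 mol %), Et3N, DMF (degassed), 60 °C
Reagents that add atoms: none
Why: Sonogashira coupling of the aryl bromide with the terminal alkyne tolerates the free phenols and the aldehyde and touches neither the stereocentre nor the alkene geometry.

Step 13
Reactants: 15 2,4-dihydroxy-3-methyl-6-[(3E,5E,7S)-5,7-dimethylnona-3,5-dien-1-yn-1-yl]benzaldehyde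
Product: 17 2,4-dihydroxy-3-methyl-6-[(3E,5E,7S)-5,7-dimethyl-2-oxonona-3,5-dien-1-yl]benzaldehyde, via 2-benzopyrylium trifluoroacetate 16 (not isolated)
Conditions: Au(OAc)3 (5 mol %), TFA/ClCH2CH2Cl 1:10, rt, 15 min; evaporate; then MeCN/H2O, phosphate buffer pH 7, rt
Reagents that add atoms: water, O
Why: Trivalent gold activates the alkyne for 6-endo-dig attack by the aldehyde oxygen (carbonyl-assisted cycloisomerisation), and water then adds at C1 of the pyrylium salt and ring-opens the pseudo-base, so the alkyne is hydrated regiospecifically to the benzyl dienyl ketone.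

Step 14
Reactants: 17 2,4-dihydroxy-3-methyl-6-[(3E,5E,7S)-5,7-dimethyl-2-oxonona-3,5-dien-1-yl]benzaldehyde
Product: 19 (7R)-7-hydroxy-7-methyl-3-[(1E,3E,5S)-3,5-dimethylhepta-1,3-dien-1-yl]-6H-isochromene-6,8(7H)-dione, via ortho-quinol 18 (not isolated)
Conditions: flavin-dependent monooxygenase (AzaH-type, FAD, E. coli lysate), NADP+ (2 mol %), phosphite dehydrogenase, Na2HPO3 (3 equiv), air, 50 mM potassium phosphate pH 8.0 (no amine buffer), 5 % DMSO, 30 °C; then pH 4, EtOAc
Reagents that add atoms: dioxygen, O=O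
Why: The enzyme's C4a-hydroperoxyflavin hydroxylates the methyl-bearing carbon of the bound phenolate from one face (enzymatic oxidative dearomatisation), setting the quaternary centre as R, and the ortho-quinol then closes ring B by hemiacetal formation and loss of water.

Step 15
Reactants: 19 (7R)-7-hydroxy-7-methyl-3-[(1E,3E,5S)-3,5-dimethylhepta-1,3-dien-1-yl]-6H-isochromene-6,8(7H)-dione
Product: 20 (7R)-7-methyl-3-[(1E,3E,5S)-3,5-dimethylhepta-1,3-dien-1-yl]-6,8-dioxo-7,8-dihydro-6H-isochromen-7-yl acetate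
Conditions: Ac2O, Et3N, DMAP (cat.), CH2Cl2, 0 °C → rt
Reagents that add atoms: acetic anhydride, CC(=O)OC(C)=O
Why: DMAP-catalysed acylation of the tertiary alcohol occurs at oxygen only, with retention at C7, and tertiary amines do not open the pyran ring.

Step 16
Reactants: 20 (7R)-7-methyl-3-[(1E,3E,5S)-3,5-dimethylhepta-1,3-dien-1-yl]-6,8-dioxo-7,8-dihydro-6H-isochromen-7-yl acetate
Product: 21 7-epi-sclerotiorin, (7S)-5-chloro-7-methyl-3-[(1E,3E,5S)-3,5-dimethylhepta-1,3-dien-1-yl]-6,8-dioxo-7,8-dihydro-6H-isochromen-7-yl acetate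
Conditions: NCS (1.05 equiv), MeCN, 0 °C → rt, dark
Reagents that add atoms: N-chlorosuccinimide, O=C1CCC(=O)N1Cl
Why: Electrophilic chlorination goes to C5, the most nucleophilic carbon of the doubly vinylogous ester; C7 is untouched, and its descriptor changes from R to S only because chlorine raises the CIP rank of the C6 branch.

## Compound list

1 | tiglic acid, (E)-2-methylbut-2-enoic acid | C/C=C(\C)C(=O)O | starting material
2 | (S)-2-methylbutanoic acid | CC[C@H](C)C(=O)O | intermediate
3 | (S)-2-methylbutan-1-ol | CC[C@H](C)CO | intermediate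
4 | (S)-2-methylbutanal | CC[C@H](C)C=O | intermediate (not isolated)
5 | ethyl (S,E)-2,4-dimethylhex-2-enoate | CC[C@H](C)/C=C(C)/C(=O)OCC | intermediate
6 | (S,E)-2,4-dimethylhex-2-en-1-ol | CC[C@H](C)/C=C(C)/CO | intermediate
7 | (S,E)-2,4-dimethylhex-2-enal | CC[C@H](C)/C=C(C)/C=O | intermediate
8 | trimethyl[(3E,5E,7S)-5,7-dimethylnona-3,5-dien-1-yn-1-yl]silane | CC[C@H](C)/C=C(C)/C=C/C#C[Si](C)(C)C | intermediate
9 | (3E,5E,7S)-5,7-dimethylnona-3,5-dien-1-yne | CC[C@H](C)/C=C(C)/C=C/C#C | intermediate
10 | 2,6-dimethoxytoluene | COc1cccc(OC)c1C | starting material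
11 | 2-(3,5-dimethoxy-4-methylphenyl)-4,4,5,5-tetramethyl-1,3,2-dioxaborolane | COc1cc(B2OC(C)(C)C(C)(C)O2)cc(OC)c1C | intermediate
12 | 5-bromo-1,3-dimethoxy-2-methylbenzene | COc1cc(Br)cc(OC)c1C | intermediate
13 | 6-bromo-2,4-dimethoxy-3-methylbenzaldehyde | COc1cc(Br)c(C=O)c(OC)c1C | intermediate
14 | 6-bromo-2,4-dihydroxy-3-methylbenzaldehyde | Cc1c(O)cc(Br)c(C=O)c1O | intermediate
15 | 2,4-dihydroxy-3-methyl-6-[(3E,5E,7S)-5,7-dimethylnona-3,5-dien-1-yn-1-yl]benzaldehyde | CC[C@H](C)/C=C(C)/C=C/C#Cc1cc(O)c(C)c(O)c1C=O | intermediate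
16 | 6,8-dihydroxy-7-methyl-3-[(1E,3E,5S)-3,5-dimethylhepta-1,3-dien-1-yl]isochromenylium trifluoroacetate | CC[C@H](C)/C=C(C)/C=C/c1cc2cc(O)c(C)c(O)c2c[o+]1.[O-]C(=O)C(F)(F)F | intermediate (not isolated)
17 | 2,4-dihydroxy-3-methyl-6-[(3E,5E,7S)-5,7-dimethyl-2-oxonona-3,5-dien-1-yl]benzaldehyde | CC[C@H](C)/C=C(C)/C=C/C(=O)Cc1cc(O)c(C)c(O)c1C=O | intermediate
18 | (5R)-4,5-dihydroxy-5-methyl-6-oxo-2-[(3E,5E,7S)-5,7-dimethyl-2-oxonona-3,5-dien-1-yl]cyclohexa-1,3-diene-1-carbaldehyde | CC[C@H](C)/C=C(C)/C=C/C(=O)CC1=C(C=O)C(=O)[C@](C)(O)C(O)=C1 | intermediate (not isolated)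
19 | (7R)-7-hydroxy-7-methyl-3-[(1E,3E,5S)-3,5-dimethylhepta-1,3-dien-1-yl]-6H-isochromene-6,8(7H)-dione | CC[C@H](C)/C=C(C)/C=C/C1=CC2=CC(=O)[C@@](C)(O)C(=O)C2=CO1 | intermediate
20 | (7R)-7-methyl-3-[(1E,3E,5S)-3,5-dimethylhepta-1,3-dien-1-yl]-6,8-dioxo-7,8-dihydro-6H-isochromen-7-yl acetate | CC[C@H](C)/C=C(C)/C=C/C1=CC2=CC(=O)[C@@](C)(OC(C)=O)C(=O)C2=CO1 | intermediate
21 | 7-epi-sclerotiorin, (7S)-5-chloro-7-methyl-3-[(1E,3E,5S)-3,5-dimethylhepta-1,3-dien-1-yl]-6,8-dioxo-7,8-dihydro-6H-isochromen-7-yl acetate | CC[C@H](C)/C=C(C)/C=C/C1=CC2=C(Cl)C(=O)[C@@](C)(OC(C)=O)C(=O)C2=CO1 | target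

## Step count and weak points

Total steps: 16. Longest linear sequence: 12 (steps 1–7, then 12–16); the aryl branch (steps 8–11) joins at step 12.

The three steps most likely to fail:

**Step 13 (cyclisation and hydrolysis to the keto-aldehyde).** The pyrylium salt may be slow to ring-open, or the dienyl chain may suffer in TFA. The fallback sets out from 15 and comes back at 17. Cyclise 15 with AgOTf (5 mol %) in MeOH/CH2Cl2 at rt, so that the 6-endo product is trapped as the neutral mixed acetal 3-[(1E,3E,5S)-3,5-dimethylhepta-1,3-dien-1-yl]-1-methoxy-7-methyl-1H-isochromene-6,8-diol F1 (both C1 epimers). Purify it on buffered silica, then unmask it with AcOH/H2O/THF at rt to give 17. No pyrylium salt is handled in strong acid.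

**Step 14 (enzymatic dearomatisation).** In buffer 17 sits partly as its cyclic lactol and is lipophilic, so turnover may stall. The fallback sets out from 15 and comes back at 19. Offer the alkyne 15, which cannot lactolise, to the same flavin-dependent monooxygenase with the same cofactor recycling and 10 % DMSO. This gives the ortho-quinol alkyne (5R)-4,5-dihydroxy-5-methyl-6-oxo-2-[(3E,5E,7S)-5,7-dimethylnona-3,5-dien-1-yn-1-yl]cyclohexa-1,3-diene-1-carbaldehyde F2. Ring B is then closed afterwards by cycloisomerisation with Au(OAc)3 (5 mol %) in ClCH2CH2Cl at rt (or CuI with iPr2NEt), giving 19. The order of dearomatisation and ketone formation is thereby reversed.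

**Step 16 (late chlorination beside a diene).** NCS may also attack C4 or the side-chain diene. The fallback sets out from 19 and comes back at 21. Chlorinate the free alcohol 19 first (NCS, MeCN, 0 °C) to (7S)-5-chloro-7-hydroxy-7-methyl-3-[(1E,3E,5S)-3,5-dimethylhepta-1,3-dien-1-yl]-6H-isochromene-6,8(7H)-dione F3. This polar alcohol is easily freed from over-chlorinated material. Then acetylate F3 (Ac2O, Et3N, DMAP, CH2Cl2) to 21.

## Further compounds

F1 | step 13 | 3-[(1E,3E,5S)-3,5-dimethylhepta-1,3-dien-1-yl]-1-methoxy-7-methyl-1H-isochromene-6,8-diol (C1 epimers) | CC[C@H](C)/C=C(C)/C=C/C1=Cc2cc(O)c(C)c(O)c2C(OC)O1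
F2 | step 14 | (5R)-4,5-dihydroxy-5-methyl-6-oxo-2-[(3E,5E,7S)-5,7-dimethylnona-3,5-dien-1-yn-1-yl]cyclohexa-1,3-diene-1-carbaldehyde | CC[C@H](C)/C=C(C)/C=C/C#CC1=C(C=O)C(=O)[C@](C)(O)C(O)=C1
F3 | step 16 | (7S)-5-chloro-7-hydroxy-7-methyl-3-[(1E,3E,5S)-3,5-dimethylhepta-1,3-dien-1-yl]-6H-isochromene-6,8(7H)-dione | CC[C@H](C)/C=C(C)/C=C/C1=CC2=C(Cl)C(=O)[C@@](C)(O)C(=O)C2=CO1
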